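The readings were computed for an exercise, and the scatter is random.

A reading of the delta flask at 16 min shows target made less target lost, so two times are reckoned here from the earlier runs: the fill time, which is the substrate charge over the opening rate, and the loss time of target.

| flask | substrate | partner | time |
|---|---|---|---|
| zeta | 0.0800 M | 0.0800 M |  |
| eta | 0.120 M | 0.0800 M |  |
| delta | 0.240 M | 0.240 M | 16 min |

| run | time / min | [target] / M |
|---|---|---|
| zeta run | 2.3 | 0.0104 |
| zeta run | 4.6 | 0.0166 |
| zeta run | 6.9 | 0.0221 |
| zeta run | 9.1 | 0.0254 |
| zeta run | 11 | 0.0275 |
| zeta run | 14 | 0.0301 |
| zeta run | 16 | 0.0310 |
| eta run | 2.3 | 0.0123 |
| eta run | 4.6 | 0.0203 |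
| eta run | 6.9 | 0.0261 |
| eta run | 9.1 | 0.0293 |
| eta run | 11 | 0.0326 |
| eta run | 14 | 0.0350 |
| eta run | 16 | 0.0356 |

(scatter of a reading: 6 × 10⁻⁴ M)

- Overall: substrate + partner -> target.
- Constant volume, constant temperature.
- A reading of a species includes what of it is bound.
- An order is taken over about fifteen percent of the charge, up and down.

* how the opening rate goes with [substrate] round the charge of the zeta run: the exponent of the rate at two percent of substrate gone to target (one fixed amount of target, the same in the runs compared)
* target in the delta run at 16 min, as a share of the substrate charged

The first interval of the zeta run gives an opening rate of 0.00452 M/min, and the first eta reading set against it gives a substrate order of 0.414, read at a fixed time. Partner order was not varied, so it is taken as one from the overall equation. At 14 min in the zeta run, the target reading leaves 62.4 % of the substrate. These orders then allow formation of 0.00232 M/min, but the last readings climb at 7.00 × 10⁻⁴ M/min, which is slower. Reading that gap as target disappearing gives the loss time, target present over its rate of disappearance 18.6 min.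

At the delta charges, the same orders give a fill time of 11.2 min, shorter than the loss time. Treating the delta flask as a consecutive reaction, with target as the intermediate of two first-order steps, gives 46.0 % of the charge at 16 min.

The forecast differs slightly from this reckoning, with 0.5 for the order and 45 % for the delta share: “I expect about 45%, with wide uncertainty”.

The simulation gives an order of 0.46 and a delta share of 51.1 %.

    substrate + partner → target (1.614 /M/min)
    substrate + 2 partner → target + partner (26.28 /M²/min)
    target → decomposed product (0.03396 /min)
    substrate + partner ⇌ idle substrate-reagent adduct, settled at all times (20.20 /M)

The passing of target into decomposed product takes target out of the delta flask: the run without that step reaches 72.7 % at 16 min, against 51.1 % with it, a difference of 22 percentage points. The loss time of 18.6 min and the fill time of 11.2 min reckon a surviving share of 60.6 % for the delta target at 16 min, while the run with the step set over the run without it gives a larger share, 70.3 %.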